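**Retrosynthetic overview**
- Target ⇐ global O-debenzylation ⇐ oxidation of the benzylic CH2 of an 8-phenacyl flavan (a deoxybenzoin) to the 1,2-diketone.
- Key disconnection, C8–CH2: the C8–H of the (2S)-tri-O-benzyl flavan acts as arene nucleophile toward the α-carbon of 4'-benzyloxyacetophenone, made electrophilic as a trivalent-iodine enolonium species (from its silyl enol ether). Two natively nucleophilic carbons are joined and C8 needs no pre-functionalisation.
- Flavan ⇐ Mitsunobu ring closure with inversion ⇐ (R)-carbinol from asymmetric transfer hydrogenation ⇐ dihydrochalcone ⇐ aldol of dibenzylated phloroglucinaldehyde with the same acetophenone, which is used twice.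
- Ring order: ring A, ring B and the aroyl ring are bought as arenes; only the pyran ring C is formed (step 5); C2 is the only stereocentre.

Assumption: the stereocentre written in the SMILES is C2 of the chroman ring and has the S configuration (flavan numbering is used throughout).

**Step 1**
Reactants: 1 2,4,6-trihydroxybenzaldehyde
Product: 2 2,4-bis(benzyloxy)-6-hydroxybenzaldehyde
Conditions: BnBr (2.1 equiv), K2CO3 (2.2 equiv), DMF, 0 °C to rt
Reagents that add atoms: benzyl bromide, BrCc1ccccc1
Why: Williamson etherification stops at the bis-ether because the last hydroxyl is hydrogen-bonded to the formyl group and is a poor nucleophile, as is usual for acylphloroglucinols; no stereocentre is involved.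

**Step 2**
Reactants: 2 2,4-bis(benzyloxy)-6-hydroxybenzaldehyde; 3 1-[4-(benzyloxy)phenyl]ethan-1-one
Product: 4 (E)-3-[2,4-bis(benzyloxy)-6-hydroxyphenyl]-1-[4-(benzyloxy)phenyl]prop-2-en-1-one
Conditions: KOH (50% aq, excess), EtOH/THF, rt to 50 °C; then AcOH to pH 6
Reagents that add atoms: none
Why: Claisen–Schmidt aldol condensation of the methyl ketone enolate with the aldehyde, followed by E1cB loss of water, gives the conjugated (E)-enone; the phenoxide slows the addition but does not stop it, and the mildly acidic quench avoids flavylium formation.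

**Step 3**
Reactants: 4 (E)-3-[2,4-bis(benzyloxy)-6-hydroxyphenyl]-1-[4-(benzyloxy)phenyl]prop-2-en-1-one
Product: 5 3-[2,4-bis(benzyloxy)-6-hydroxyphenyl]-1-[4-(benzyloxy)phenyl]propan-1-one
Conditions: H2 (1 atm), RhCl(PPh3)3 (5 mol %), THF/EtOH, 40 °C
Reagents that add atoms: none
Why: Homogeneous hydrogenation with RhCl(PPh3)3 saturates the disubstituted enone C=C without hydrogenolysis of the benzyl ethers and without reducing the aryl ketone.

**Step 4**
Reactants: 5 3-[2,4-bis(benzyloxy)-6-hydroxyphenyl]-1-[4-(benzyloxy)phenyl]propan-1-one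
Product: 6 (1R)-1-[4-(benzyloxy)phenyl]-3-[2,4-bis(benzyloxy)-6-hydroxyphenyl]propan-1-ol
Conditions: RuCl[(R,R)-TsDPEN](p-cymene) (1 mol %), HCO2H/Et3N (1:1), DMF, 40 °C
Reagents that add atoms: none
Why: Noyori–Ikariya asymmetric transfer hydrogenation: the (R,R)-TsDPEN ruthenium hydride delivers hydride to the Si face of the aryl ketone through the CH/π-organised six-membered transition state, giving the (R)-carbinol (same sense as acetophenone to (R)-1-phenylethanol, typically ≥95% ee), while the near-neutral formate medium avoids acid cyclodehydration of the keto-phenol.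

**Step 5**
Reactants: 6 (1R)-1-[4-(benzyloxy)phenyl]-3-[2,4-bis(benzyloxy)-6-hydroxyphenyl]propan-1-ol
Product: 7 (2S)-5,7-bis(benzyloxy)-2-[4-(benzyloxy)phenyl]chromane
Conditions: PPh3, DIAD, THF, 0 °C
Reagents that add atoms: none
Why: Intramolecular Mitsunobu etherification: the phenol displaces the oxyphosphonium-activated benzylic oxygen in a 6-exo-tet SN2 closure with inversion, so the (R)-carbinol gives the (2S)-flavan, as in Mitsunobu closures of benzyloxyaryl carbinols used for flavan-3-ols.

**Step 6**
Reactants: 3 1-[4-(benzyloxy)phenyl]ethan-1-one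
Product: 8 {1-[4-(benzyloxy)phenyl]ethenyl}oxy(trimethyl)silane
Conditions: TMSOTf, Et3N, CH2Cl2, 0 °C
Reagents that add atoms: trimethylsilyl trifluoromethanesulfonate, C[Si](C)(C)OS(=O)(=O)C(F)(F)F
Why: Soft enolisation of the methyl ketone (silyl triflate plus amine) gives the only possible silyl enol ether; the aryl benzyl ether is inert.

**Step 7**
Reactants: 7 (2S)-5,7-bis(benzyloxy)-2-[4-(benzyloxy)phenyl]chromane; 8 {1-[4-(benzyloxy)phenyl]ethenyl}oxy(trimethyl)silane
Product: 10 2-{(2S)-5,7-bis(benzyloxy)-2-[4-(benzyloxy)phenyl]chroman-8-yl}-1-[4-(benzyloxy)phenyl]ethan-1-one, via enolonium tosylate 9 (not isolated)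
Conditions: PhI(OH)OTs (1.5 equiv), BF3·OEt2 (1.5 equiv), CH2Cl2, −78 °C, then 8 (1.5 equiv), 10 min; then 7 (1.0 equiv), −78 to −40 °C; aq NaHCO3
Reagents that add atoms: none
Why: Proposed new method: BF3-activated PhI(OH)OTs oxidises silyl enol ether 8 at −78 °C to the phenacyl(phenyl)iodonium (enolonium) species 9, whose α-keto carbon is a strong electrophile with iodobenzene as leaving group; because the oxidant is consumed before the arene is added, 7 meets only the carbon electrophile and attacks it in a Friedel–Crafts sense through C8 (activated by O1, 7-OBn and 5-OBn and less hindered than C6, which sits between two benzyloxy groups); the closest known reactions are the metal-free α-arylation of ketones with indoles and pyrroles through trivalent-iodine enolonium species and the C8-selective attack of bulky carbocations on 5,7-di-O-benzyl flavans in procyanidin couplings; C2 is not involved and is stable to BF3 at this temperature.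

**Step 8**
Reactants: 10 2-{(2S)-5,7-bis(benzyloxy)-2-[4-(benzyloxy)phenyl]chroman-8-yl}-1-[4-(benzyloxy)phenyl]ethan-1-one
Product: 11 1-{(2S)-5,7-bis(benzyloxy)-2-[4-(benzyloxy)phenyl]chroman-8-yl}-2-[4-(benzyloxy)phenyl]ethane-1,2-dione
Conditions: SeO2 (2 equiv), 1,4-dioxane/H2O (20:1), 95 °C
Reagents that add atoms: selenium dioxide, O=[Se]=O
Why: Riley oxidation: SeO2 oxidises the doubly activated methylene (benzylic to the trialkoxyarene and α to the ketone) through its enol to the 1,2-diketone; no other position enolises and C2 is untouched.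

**Step 9**
Reactants: 11 1-{(2S)-5,7-bis(benzyloxy)-2-[4-(benzyloxy)phenyl]chroman-8-yl}-2-[4-(benzyloxy)phenyl]ethane-1,2-dione
Product: 12 1-[(2S)-5,7-dihydroxy-2-(4-hydroxyphenyl)chroman-8-yl]-2-(4-hydroxyphenyl)ethane-1,2-dione
Conditions: H2 (1 atm), 10% Pd/C, EtOAc/MeOH, rt, stopped after uptake of 4 equiv H2
Reagents that add atoms: none
Why: Catalytic hydrogenolysis cleaves the four aryl benzyl ethers much faster than it reduces the hindered, electron-rich diaryl diketone or the ring C2–O1 bond (as in debenzylation of benzylated flavans), so the 2S centre is retained.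

**Compound list**
1 | 2,4,6-trihydroxybenzaldehyde | O=Cc1c(O)cc(O)cc1O | starting material
2 | 2,4-bis(benzyloxy)-6-hydroxybenzaldehyde | O=Cc1c(O)cc(OCc2ccccc2)cc1OCc1ccccc1 | intermediate
3 | 1-[4-(benzyloxy)phenyl]ethan-1-one | CC(=O)c1ccc(OCc2ccccc2)cc1 | starting material
4 | (E)-3-[2,4-bis(benzyloxy)-6-hydroxyphenyl]-1-[4-(benzyloxy)phenyl]prop-2-en-1-one | O=C(/C=C/c1c(O)cc(OCc2ccccc2)cc1OCc1ccccc1)c1ccc(OCc2ccccc2)cc1 | intermediate
5 | 3-[2,4-bis(benzyloxy)-6-hydroxyphenyl]-1-[4-(benzyloxy)phenyl]propan-1-one | O=C(CCc1c(O)cc(OCc2ccccc2)cc1OCc1ccccc1)c1ccc(OCc2ccccc2)cc1 | intermediate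
6 | (1R)-1-[4-(benzyloxy)phenyl]-3-[2,4-bis(benzyloxy)-6-hydroxyphenyl]propan-1-ol | O[C@@H](c1ccc(OCc2ccccc2)cc1)CCc1c(O)cc(OCc2ccccc2)cc1OCc1ccccc1 | intermediate
7 | (2S)-5,7-bis(benzyloxy)-2-[4-(benzyloxy)phenyl]chromane | C(Oc1cc(OCc2ccccc2)c2c(c1)O[C@H](c1ccc(OCc3ccccc3)cc1)CC2)c1ccccc1 | intermediate
8 | {1-[4-(benzyloxy)phenyl]ethenyl}oxy(trimethyl)silane | C=C(O[Si](C)(C)C)c1ccc(OCc2ccccc2)cc1 | intermediate
9 | {2-[4-(benzyloxy)phenyl]-2-oxoethyl}(phenyl)iodonium 4-methylbenzenesulfonate (enolonium species, drawn C-bound) | O=C(C[I+]c1ccccc1)c1ccc(OCc2ccccc2)cc1.Cc1ccc(S(=O)(=O)[O-])cc1 | intermediate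
10 | 2-{(2S)-5,7-bis(benzyloxy)-2-[4-(benzyloxy)phenyl]chroman-8-yl}-1-[4-(benzyloxy)phenyl]ethan-1-one | O=C(Cc1c(OCc2ccccc2)cc(OCc2ccccc2)c2c1O[C@H](c1ccc(OCc3ccccc3)cc1)CC2)c1ccc(OCc2ccccc2)cc1 | intermediate
11 | 1-{(2S)-5,7-bis(benzyloxy)-2-[4-(benzyloxy)phenyl]chroman-8-yl}-2-[4-(benzyloxy)phenyl]ethane-1,2-dione | O=C(C(=O)c1c(OCc2ccccc2)cc(OCc2ccccc2)c2c1O[C@H](c1ccc(OCc3ccccc3)cc1)CC2)c1ccc(OCc2ccccc2)cc1 | intermediate
12 | 1-[(2S)-5,7-dihydroxy-2-(4-hydroxyphenyl)chroman-8-yl]-2-(4-hydroxyphenyl)ethane-1,2-dione | O=C(C(=O)c1c(O)cc(O)c2c1O[C@H](c1ccc(O)cc1)CC2)c1ccc(O)cc1 | target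

**Step count**
Total steps: 9. Longest linear sequence: 8 (steps 1, 2, 3, 4, 5, 7, 8, 9); step 6 is a one-step branch from 3.

**Steps most likely to fail, with fallbacks**

Step 7 (enolonium arylation at C8). Risks are single-electron oxidation of the very electron-rich ring A by trivalent iodine, a C6/C8 mixture, and double alkylation. The fallback sets out from 7 and reverses the polarity of the arene carbon instead. NBS in CH2Cl2 at −78 °C brominates C8 selectively (as with benzylated catechins) to give (2S)-5,7-bis(benzyloxy)-2-[4-(benzyloxy)phenyl]-8-bromochromane F1. Palladium-catalysed α-arylation of ketone 3 with this bromide (Pd2(dba)3 as zerovalent palladium source, XPhos, NaOt-Bu, toluene, 80 °C) then joins the same two carbons, and the route is rejoined at 10.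

Step 5 (Mitsunobu closure). The 4-benzyloxybenzylic oxyphosphonium can leak into an SN1 pathway and erode the ee. The fallback sets out from 5 and sets C2 under catalyst control instead of by substitution. Cyclodehydration (TsOH cat., toluene, reflux with water removal) gives 5,7-bis(benzyloxy)-2-[4-(benzyloxy)phenyl]-4H-chromene F2. Asymmetric hydrogenation of this cyclic enol ether ([Ir(cod)(P,N)]BArF with a chiral phosphinite–oxazoline P,N ligand, enantiomer chosen to give 2S; H2 50 bar, CH2Cl2) gives the flavan, and the route is rejoined at 7, bypassing 6.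

Step 9 (debenzylation next to the diketone). The diketone may be over-reduced to the benzoin, or the C2–O1 bond may be hydrogenolysed. The fallback sets out from 11 and replaces reduction by Lewis-acid dealkylation: BCl3 with pentamethylbenzene as benzyl-cation scavenger, CH2Cl2, −78 °C, then MeOH quench. This cannot reduce the diketone and arrives directly at 12; it makes no new compound (F0).

**Further compounds**
F1 | step 7 | (2S)-5,7-bis(benzyloxy)-2-[4-(benzyloxy)phenyl]-8-bromochromane | Brc1c(OCc2ccccc2)cc(OCc2ccccc2)c2c1O[C@H](c1ccc(OCc3ccccc3)cc1)CC2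
F2 | step 5 | 5,7-bis(benzyloxy)-2-[4-(benzyloxy)phenyl]-4H-chromene | C(Oc1cc(OCc2ccccc2)c2c(c1)OC(c1ccc(OCc3ccccc3)cc1)=CC2)c1ccccc1
F0 | step 9 | none | none
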